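## Structural features

The target, (1R,2S,5R,6S)-2,6-bis(4-hydroxy-3-methoxyphenyl)-3,7-dioxabicyclo[3.3.0]octane-1,5-diol, is a C2-symmetric furofuran in which ring A (C1–C2–O3–C4–C5) and ring B (C5–C6–O7–C8–C1) are two tetrahydrofurans cis-fused through the C1–C5 bond. Four stereocentres stand in a row, C2–C1–C5–C6: C1 and C5 are adjacent tertiary carbinols with both hydroxyls on the convex face, and each aryl group at C2 and C6 is exo, cis to the hydroxyl of the neighbouring bridgehead. The bonds C2–O3 and C6–O7 are benzylic ethers para to an oxygen substituent, so they ionise in acid and can be hydrogenolysed. The phenols are easily oxidised, and the tertiary 1,2-diol beside two benzylic carbons invites pinacol-type shifts whenever a cation appears at C2 or C6. The real difficulty is to make two neighbouring, fully substituted, oxygen-bearing carbons in one absolute sense and as the chiral pair, not the meso pair. The key step uses the branching at the bridgeheads, where C1 carries C2 and C8 and C5 carries C6 and C4. With C2/C6 as aryl ketones and C8/C4 as esters, C1 and C5 are the α-carbons of two β-keto esters joined head to head: acidic, stereolabile and open to enolate oxidation, which makes the C1–O and C5–O bonds before either ring exists.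

## Logic of the disconnections

14 ⇐ 13. The two phenolic O–CH2Ph bonds are cut. The phenols have to be masked because every earlier operation (base, peroxide, hydride, acid) would deprotonate, oxidise or ionise them. The gain is that all earlier intermediates are neutral and non-phenolic. The demand on the forward step is chemoselectivity: hydrogenolysis must stop at the aryl benzyl ethers and spare C2–O3 and C6–O7.

13 ⇐ 11 (through 12). The ring bonds C2–O3 and C6–O7 are cut, which opens ring A and ring B. These bonds form most easily: C2 and C6 give stabilised p-alkoxybenzylic cations, and the primary hydroxyls on C4 and C8 sit five atoms away. The gain is the loss of both rings and of C2/C6 as fixed stereocentres. The demand is that each closure puts its aryl group exo and that the cation is trapped faster than it rearranges.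

11 ⇐ 9 (through 10). No skeletal bond is cut; the oxidation level is raised. The carbinols C2/C6 become aryl ketones and the hydroxymethyl carbons C4/C8 become tert-butyl esters. This turns C1 and C5 into β-keto ester α-carbons for the next cut and leaves only two stereocentres. The forward reduction must be exhaustive, and hydride must reach the ketones before the α-hydroxy-β-keto ester can fragment by retro-Claisen or retro-aldol cleavage.

9 ⇐ 7 (through 8). The bonds C1–O and C5–O are cut; this is the strategic disconnection. Removing the two hydroxyls leaves two C–H bonds that are the most acidic in the molecule, so the C–O bonds can be made by enolate oxidation on an open chain instead of at a hindered bridgehead. The gain is a precursor with no fixed stereocentre, since both centres epimerise through the enol. The demand is two oxidations in the same absolute sense, with the catalyst overriding the first new centre in the second one. The esters are tert-butyl because ester bulk is the known lever for selectivity in this reaction class and protects the products from hydroxide.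

7 ⇐ 5 (through 6). The central bond C1–C5 is cut, which divides the C2-symmetric skeleton into two identical halves. Both carbons are enolate carbons, so the forward step must be an oxidative coupling in which one half is made electrophilic by halogenation in the flask. The gain is that the problem is halved. The demand is exact control of the oxidant so that the reaction stops at the dimer; the new centres need no control.

5 ⇐ 3 + 4. The bond C1–C2 is cut as a Claisen disconnection into an aroyl donor, 3, and the enolate of 4. Both pieces are simple, and 4 is commercial. The forward step must be a clean crossed condensation, which a non-enolisable acyl donor, a hindered acetate and an excess of enolate secure.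

3 ⇐ 1 + 2. The aryl ether O–CH2Ph bond is cut. One alkylation masks the phenol, and the methyl ester already present in 1 is the acyl donor, so no separate activation of the carboxyl group is needed.

## Other disconnections considered

Alternative 1: The cut is at the two aryl–carbon bonds, C2–aryl and C6–aryl. This leaves the aryl-free meso core as its bis(acetone oxime) ether A1 and the aryl iodide A2.
- Forward key step: Pd(OAc)2 (divalent palladium) with a chiral mono-N-protected amino acid would bind an oxime nitrogen and cleave the exo C–H bond at C2 through a five-membered palladacycle. Oxidative addition of A2 and reductive elimination would make the aryl–carbon bond. A second event at C6 would give A3.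
- In its favour: it is the most convergent plan and the aryl groups arrive last. Exo selectivity is natural because each directing oxygen lies on the convex face beside the exo hydrogens. On convergence and on control of C2/C6 it is better than the chosen plan, which relies on a cationic ring closure.
- Against it here: A1 has four equivalent methylene groups and each oxime reaches two of them. The catalyst must pick one of four enantiotopic sites and then send the second aryl group to C6, not to C8 or C4. α-Oxygenated methylene C–H bonds are not an established substrate class for enantioselective arylation. A tertiary O-alkyl oxime cannot be made by SN2 alkylation, and its reductive removal endangers C2–O3 and C6–O7.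
- Comparison: both plans use the C2 symmetry, on which they are equal. Structurally this plan needs the bridgehead diol first and then attacks unactivated C–H bonds, whereas the chosen plan forms C1–O and C5–O at the two most acidic carbons. Mechanistically, metalation at an ether carbon is far less certain than enolate formation. In step count the two are about equal once the making of A1 and the removal of the oximes are counted.

Alternative 2: The cuts are C1–C2 and C5–C6 (aldol) together with O3–C4 and O7–C8 (lactone).
- Forward key step: the tartrate acetonide A4 would be enolised with LiN(iPr)2 and added to the aldehyde A5, and the aldolate would lactonise onto the ester of the neighbouring carbon. A second enolisation, aldol addition and lactonisation would complete the propellane bis-lactone A6.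
- In its favour: the configuration of C1 and C5 comes from the chiral pool, so no asymmetric catalysis is needed; on this point it is better than the chosen plan. The key operation makes four bonds, both rings and all four stereocentres. The face of the second aldol is fixed by the cis ring fusion.
- Against it here: the enolate of A4 loses its β-alkoxide readily above low temperature. The first aldol must enter cis to the neighbouring ester so that lactonisation is possible. The C2/C6 configuration is set kinetically in the aldol and cannot be corrected easily. After the key step, C4 and C8 must be taken from lactone carbonyl to CH2 beside ionisable benzylic C–O bonds, and an acetonide must be removed from a strained propellane.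
- Comparison: structurally it is superior in the source of chirality. Mechanistically it is more delicate (unstable enolate, two cryogenic cycles). In step economy it is about equal to the chosen plan, because the lactone reduction most plausibly runs through ring opening and reclosure, as in steps 5 and 6.

Alternative 3: The cut is the central bond C1–C5.
- Forward key step: SmI2 (divalent samarium) would reduce one ketone of the eight-membered diketone A7 to a ketyl. The ketyl would add across the ring to the second carbonyl and close ring A and ring B at once, giving the cis-diol A8, which is identical with 13.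
- In its favour: one step makes the central bond, both rings and both carbinols. A cis-diol is the natural result of a transannular, samarium-bridged coupling. Only one deprotection follows, so after the key step it is shorter than the chosen plan.
- Against it here: the stereocentres of A7 that would control the bridgeheads are benzylic and α to a ketone, so they epimerise easily. Each ketone is flanked on both sides by ether oxygens, and reductive cleavage of an α-alkoxy ketone by SmI2 competes with coupling. A head-to-tail medium-ring diketone such as A7 is hard to make.
- Comparison: structurally it relies on labile preset centres, whereas the chosen plan sets the robust centres first and the adjustable ones last. Mechanistically, a ketyl that can expel alkoxide is less dependable than an enolate. In step economy the end game is better, but the route to A7 is longer and less certain.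

Key step: step 4

Remarks on the chemistry:
- The aroyl unit is taken from commercial methyl vanillate (methyl 4-hydroxy-3-methoxybenzoate), so that a single O-benzylation gives the acyl donor of the Claisen condensation.
- The diaroylsuccinate and its dihydroxy product are carried as di-tert-butyl esters; the carbon skeleton and the bonds formed are unchanged.
- C1 and C5 are S in 8 and 9 and R from 10 onwards. Only the CIP ranking of the neighbours changes on reduction; no bond to these carbons is broken.
- The hand of the cinchona salt that gives (2S,3S) cannot be assigned by analogy for an acyclic enolate. The pseudoenantiomeric cinchoninium and cinchonidinium salts form nearly mirror-image ion pairs; the one that gives 9 is meant.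

## Route

Step 1
Reactants: 1 methyl vanillate (methyl 4-hydroxy-3-methoxybenzoate); 2 benzyl bromide
Product: 3 methyl 4-(benzyloxy)-3-methoxybenzoate
Conditions: 2 (1.1 equiv), K2CO3, DMF, 60 °C
Reagents that add atoms: none
Why: Williamson etherification: the potassium phenoxide of 1 displaces bromide from 2 in an SN2 reaction, while the methyl ester is untouched and serves as the acyl donor of step 2.

Step 2
Reactants: 3 methyl 4-(benzyloxy)-3-methoxybenzoate; 4 tert-butyl acetate
Product: 5 tert-butyl 3-[4-(benzyloxy)-3-methoxyphenyl]-3-oxopropanoate
Conditions: 4 (2.5 equiv), LiN(iPr)2 (2.6 equiv), THF, −78 °C; then 3, −78 → 0 °C; aq. NH4Cl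
Reagents that add atoms: none
Why: Crossed Claisen condensation: the lithium enolate of 4 adds to the non-enolisable methyl benzoate with loss of methoxide, and a second equivalent of enolate deprotonates the β-keto ester as it forms, which drives the reaction and stops further addition. The tert-butyl group suppresses self-condensation of 4.

Step 3
Reactants: 5 tert-butyl 3-[4-(benzyloxy)-3-methoxyphenyl]-3-oxopropanoate (two molecules)
Product: 7 di-tert-butyl 2,3-bis[4-(benzyloxy)-3-methoxybenzoyl]butanedioate (stereolabile mixture of meso and racemic forms), via α-iodo keto ester 6 (not isolated)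
Conditions: NaH (1.05 equiv), THF, 0 °C; then I2 (0.5 equiv), 0 °C → rt; aq. Na2S2O3
Reagents that add atoms: none
Why: Oxidative dimerisation of a β-keto ester enolate: iodine converts half of the sodium enolate into 6, which alkylates the remaining enolate at its activated secondary carbon to form C1–C5. Half an equivalent of iodine limits over-oxidation to the alkene, and the two new centres need no control because both epimerise through the enol.

Step 4
Reactants: 7 di-tert-butyl 2,3-bis[4-(benzyloxy)-3-methoxybenzoyl]butanedioate
Product: 9 di-tert-butyl (2S,3S)-2,3-bis[4-(benzyloxy)-3-methoxybenzoyl]-2,3-dihydroxybutanedioate, via monohydroxylated keto ester 8 (not isolated)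
Conditions: N-(9-anthracenylmethyl)cinchoninium or N-(9-anthracenylmethyl)cinchonidinium chloride (10 mol %, whichever pseudoenantiomer leads to the (2S,3S) diol), cumene hydroperoxide (3 equiv), 50% aq. K2HPO4, toluene, 0 °C → rt
Reagents that add atoms: cumene hydroperoxide, CC(C)(OO)c1ccccc1
Why: This is the enantioselective phase-transfer α-hydroxylation of an α-substituted β-keto ester with a hydroperoxide, run twice in one flask; that reaction is the closest known type. K2HPO4 removes the doubly activated proton at C1 (or C5) at the interface, the enolate enters toluene as a tight ion pair with the quaternary cinchona cation, and its α-carbon attacks the terminal oxygen of the hydroperoxide in an SN2 displacement at oxygen that expels cumyl oxide and leaves the C–OH bond. No ring is closed. Because 7 epimerises through its enols, both diastereomers feed one enolate, so the first centre (in 8) is set by the catalyst alone: the anthracenylmethyl wall screens one enolate face and the free C9 hydroxyl can hydrogen-bond the oxidant. The second hydroxylation at the remaining acidic carbon of 8 is slower because its neighbour is now fully substituted, but the electrophile is a single oxygen atom, and the same chiral cation must override the resident carbinol so that the C2-symmetric (2S,3S) diol forms and not the meso diol. Since a wrong face choice in either event ends as the meso diastereomer, which can be separated, the chiral diol should be enantiomerically richer than a single hydroxylation would make it. The tert-butyl esters are the substrate feature meant to secure this: ester bulk is the known lever for selectivity in this reaction class, and it shields the non-enolisable α-hydroxy-β-keto ester products from saponification and retro-Claisen attack. The weak base and low temperature are chosen to keep retro-aldol scission of the alkoxide of 8 and loss of hydroxide from its enolate slow.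

Step 5
Reactants: 9 di-tert-butyl (2S,3S)-2,3-bis[4-(benzyloxy)-3-methoxybenzoyl]-2,3-dihydroxybutanedioate
Product: 11 (2R,3R)-1,4-bis[4-(benzyloxy)-3-methoxyphenyl]-2,3-bis(hydroxymethyl)butane-1,2,3,4-tetrol (epimers at C1 and C4), via tetraol diester 10 (not isolated)
Conditions: LiAlH4 (excess), THF, −40 °C → reflux; H2O, aq. NaOH work-up
Reagents that add atoms: none
Why: Hydride reduction: the aryl ketones go first (10), then the tert-butyl esters, helped by delivery from the neighbouring alkoxyaluminates. C1 and C5 carry no hydrogen and keep all their bonds, so their configuration is retained; the new carbinols at C2 and C6 are left uncontrolled because step 6 ionises them.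

Step 6
Reactants: 11 (2R,3R)-1,4-bis[4-(benzyloxy)-3-methoxyphenyl]-2,3-bis(hydroxymethyl)butane-1,2,3,4-tetrol
Product: 13 (1R,2S,5R,6S)-2,6-bis[4-(benzyloxy)-3-methoxyphenyl]-3,7-dioxabicyclo[3.3.0]octane-1,5-diol, via monocyclic oxolane tetraol 12 (not isolated)
Conditions: camphor-10-sulfonic acid (10 mol %), CH2Cl2 (0.01 M), 0 °C → rt
Reagents that add atoms: none
Why: Twofold acid-catalysed cyclodehydration: each p-alkoxybenzylic alcohol ionises and the cation is captured by the primary hydroxyl five atoms away, closing ring A and then ring B. Each aryl group should settle on the convex face cis to the small bridgehead hydroxyl and away from the CH2O branch of the other ring, which sets C2 and C6 as S. A 2,5-diaryl oxolane formed by capture with the other benzylic hydroxyl can re-ionise under the same conditions and feed the bicycle.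

Step 7
Reactants: 13 (1R,2S,5R,6S)-2,6-bis[4-(benzyloxy)-3-methoxyphenyl]-3,7-dioxabicyclo[3.3.0]octane-1,5-diol
Product: 14 (1R,2S,5R,6S)-2,6-bis(4-hydroxy-3-methoxyphenyl)-3,7-dioxabicyclo[3.3.0]octane-1,5-diol
Conditions: H2 (1 atm), 10% Pd/C, EtOAc, rt
Reagents that add atoms: none
Why: Hydrogenolysis of aryl benzyl ethers, which are cleaved much faster than the dialkyl benzylic ether bonds C2–O3 and C6–O7. The reaction is run in a neutral solvent and stopped after two equivalents of hydrogen.

## Compound list

1 | methyl vanillate (methyl 4-hydroxy-3-methoxybenzoate) | COC(=O)c1ccc(O)c(OC)c1 | starting material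
2 | benzyl bromide | BrCc1ccccc1 | starting material
3 | methyl 4-(benzyloxy)-3-methoxybenzoate | COC(=O)c1ccc(OCc2ccccc2)c(OC)c1 | intermediate
4 | tert-butyl acetate | CC(=O)OC(C)(C)C | starting material
5 | tert-butyl 3-[4-(benzyloxy)-3-methoxyphenyl]-3-oxopropanoate | COc1cc(C(=O)CC(=O)OC(C)(C)C)ccc1OCc1ccccc1 | intermediate
6 | tert-butyl 3-[4-(benzyloxy)-3-methoxyphenyl]-2-iodo-3-oxopropanoate (racemic) | COc1cc(C(=O)C(I)C(=O)OC(C)(C)C)ccc1OCc1ccccc1 | intermediate (not isolated)
7 | di-tert-butyl 2,3-bis[4-(benzyloxy)-3-methoxybenzoyl]butanedioate (meso and racemic forms, interconverting) | COc1cc(C(=O)C(C(=O)OC(C)(C)C)C(C(=O)OC(C)(C)C)C(=O)c2ccc(OCc3ccccc3)c(OC)c2)ccc1OCc1ccccc1 | intermediate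
8 | di-tert-butyl (2S)-2,3-bis[4-(benzyloxy)-3-methoxybenzoyl]-2-hydroxybutanedioate (C3 labile) | COc1cc(C(=O)[C@](O)(C(=O)OC(C)(C)C)C(C(=O)OC(C)(C)C)C(=O)c2ccc(OCc3ccccc3)c(OC)c2)ccc1OCc1ccccc1 | intermediate (not isolated)
9 | di-tert-butyl (2S,3S)-2,3-bis[4-(benzyloxy)-3-methoxybenzoyl]-2,3-dihydroxybutanedioate | COc1cc(C(=O)[C@](O)(C(=O)OC(C)(C)C)[C@@](O)(C(=O)OC(C)(C)C)C(=O)c2ccc(OCc3ccccc3)c(OC)c2)ccc1OCc1ccccc1 | intermediate
10 | di-tert-butyl (2R,3R)-2,3-bis{[4-(benzyloxy)-3-methoxyphenyl](hydroxy)methyl}-2,3-dihydroxybutanedioate (carbinol epimers) | COc1cc(C(O)[C@](O)(C(=O)OC(C)(C)C)[C@@](O)(C(=O)OC(C)(C)C)C(O)c2ccc(OCc3ccccc3)c(OC)c2)ccc1OCc1ccccc1 | intermediate (not isolated)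
11 | (2R,3R)-1,4-bis[4-(benzyloxy)-3-methoxyphenyl]-2,3-bis(hydroxymethyl)butane-1,2,3,4-tetrol (epimers at C1 and C4) | COc1cc(C(O)[C@](O)(CO)[C@@](O)(CO)C(O)c2ccc(OCc3ccccc3)c(OC)c2)ccc1OCc1ccccc1 | intermediate
12 | (2S,3R,4R)-2-[4-(benzyloxy)-3-methoxyphenyl]-4-{[4-(benzyloxy)-3-methoxyphenyl](hydroxy)methyl}-3-(hydroxymethyl)oxolane-3,4-diol (carbinol epimers) | COc1cc([C@@H]2OC[C@@](O)(C(O)c3ccc(OCc4ccccc4)c(OC)c3)[C@@]2(O)CO)ccc1OCc1ccccc1 | intermediate (not isolated)
13 | (1R,2S,5R,6S)-2,6-bis[4-(benzyloxy)-3-methoxyphenyl]-3,7-dioxabicyclo[3.3.0]octane-1,5-diol | COc1cc([C@@H]2OC[C@@]3(O)[C@H](c4ccc(OCc5ccccc5)c(OC)c4)OC[C@@]23O)ccc1OCc1ccccc1 | intermediate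
14 | (1R,2S,5R,6S)-2,6-bis(4-hydroxy-3-methoxyphenyl)-3,7-dioxabicyclo[3.3.0]octane-1,5-diol | COc1cc([C@@H]2OC[C@@]3(O)[C@H](c4ccc(O)c(OC)c4)OC[C@@]23O)ccc1O | target

## Step count and least certain steps

Total: 7 steps. Longest linear sequence: 7 steps (1 → 14).

Step 4 (key step).
- What may go wrong: poor facial selectivity of a conformationally mobile acyclic enolate ion pair. In the second hydroxylation the resident carbinol may override the catalyst and divert material to the meso isomer. Retro-aldol scission and recombination at the alkoxide of 8 would erode the first centre, loss of hydroxide from the enolate of 8 (a Knoevenagel-type dehydration) would drain material, and the second oxidation may stall at the congested carbon.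
- Fallback (base-free oxidation and resolution in place of asymmetric induction), from 7 back to 9: 7 is oxidised without base by dimethyldioxirane in acetone at 0 °C, with a catalytic amount of nickel bis(acetylacetonate), Ni(acac)2 (divalent nickel), to speed enolisation if needed. The dioxirane transfers oxygen to the enol of each β-keto ester, which should give racemic 9 together with the meso isomer di-tert-butyl (2R,3S)-2,3-bis[4-(benzyloxy)-3-methoxybenzoyl]-2,3-dihydroxybutanedioate F1. F1 is removed by chromatography or crystallisation. Preparative chromatography on a chiral stationary phase then separates 9 from its enantiomer, di-tert-butyl (2R,3R)-2,3-bis[4-(benzyloxy)-3-methoxybenzoyl]-2,3-dihydroxybutanedioate F2.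

Step 6.
- What may go wrong: loss of control at C2 and C6 through reversible ionisation. Exo and endo aryl isomers of furofurans lie close in energy, and here the exo aryl is cis to a bridgehead hydroxyl, so prolonged equilibration could favour endo epimers. A 1,2-shift onto the benzylic cation from the neighbouring carbinol carbon (semipinacol) is the irreversible competitor.
- Fallback (closure at the primary carbons with retention at the benzylic centres, so no cation), from 9 back to 13: the ketones of 9 are reduced without chelation by NaBH4 in MeOH–THF at −40 °C. A Felkin–Anh arrangement with the α-hydroxyl anti to the incoming hydride is expected to favour di-tert-butyl (2R,3R)-2,3-bis{(S)-[4-(benzyloxy)-3-methoxyphenyl](hydroxy)methyl}-2,3-dihydroxybutanedioate F3. LiAlH4 in THF then reduces the esters to (1S,2R,3R,4S)-1,4-bis[4-(benzyloxy)-3-methoxyphenyl]-2,3-bis(hydroxymethyl)butane-1,2,3,4-tetrol F4. Bu2SnO (catalytic), TsCl and Et3N in CH2Cl2 sulfonylate only the primary hydroxyls and give (2R,3R)-2,3-bis{(S)-[4-(benzyloxy)-3-methoxyphenyl](hydroxy)methyl}-2,3-dihydroxybutane-1,4-diyl bis(4-methylbenzenesulfonate) F5. K2CO3 in MeOH at 0 °C closes each tertiary alkoxide onto its own CH2 and gives (2R,2'R)-2,2'-bis{(S)-[4-(benzyloxy)-3-methoxyphenyl](hydroxy)methyl}-2,2'-bioxirane F6; Payne migration is blocked because the carbon it would attack is fully substituted. Pyridinium p-toluenesulfonate in CH2Cl2 then lets each benzylic hydroxyl open the distal epoxide at its CH2 terminus in a 5-exo closure. This forms O3–C4 and O7–C8 with the benzylic configuration untouched and returns to 13.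

Step 7.
- What may go wrong: over-reduction, that is hydrogenolysis of the ring bonds C2–O3 and C6–O7 alongside or after debenzylation.
- Fallback (debenzylation before any benzylic ether exists), from 9 back to 14: H2 over Pd/C in EtOAc cleaves the aryl benzyl ethers of 9 and gives di-tert-butyl (2S,3S)-2,3-dihydroxy-2,3-bis(4-hydroxy-3-methoxybenzoyl)butanedioate F7; aryl ketones are reduced far more slowly than aryl benzyl ethers are cleaved. LiAlH4 (large excess) in refluxing THF gives (2R,3R)-1,4-bis(4-hydroxy-3-methoxyphenyl)-2,3-bis(hydroxymethyl)butane-1,2,3,4-tetrol F8. Camphor-10-sulfonic acid (catalytic) in THF at high dilution then closes both rings through the quinone-methide-like cations of the free p-hydroxybenzylic alcohols and gives 14 directly.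

Step 3.
- What may go wrong: over-oxidation, in which the enolate of 7 is iodinated and eliminates to the tetrasubstituted alkene; O-alkylation; and acid-induced furan formation from the 1,4-diketone on work-up.
- Fallback (two separately prepared partners in place of an oxidative homocoupling), from 5 back to 7: one half of 5 is brominated with N-bromosuccinimide and NH4OAc (catalytic) in Et2O to tert-butyl 3-[4-(benzyloxy)-3-methoxyphenyl]-2-bromo-3-oxopropanoate F9. The sodium enolate of the other half (NaH, THF, 0 °C) is alkylated with F9 to give 7, with no oxidant present once the dimer exists.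

## Further compounds

F1 | step 4 | di-tert-butyl (2R,3S)-2,3-bis[4-(benzyloxy)-3-methoxybenzoyl]-2,3-dihydroxybutanedioate (meso) | COc1cc(C(=O)[C@](O)(C(=O)OC(C)(C)C)[C@](O)(C(=O)OC(C)(C)C)C(=O)c2ccc(OCc3ccccc3)c(OC)c2)ccc1OCc1ccccc1
F2 | step 4 | di-tert-butyl (2R,3R)-2,3-bis[4-(benzyloxy)-3-methoxybenzoyl]-2,3-dihydroxybutanedioate | COc1cc(C(=O)[C@@](O)(C(=O)OC(C)(C)C)[C@](O)(C(=O)OC(C)(C)C)C(=O)c2ccc(OCc3ccccc3)c(OC)c2)ccc1OCc1ccccc1
F3 | step 6 | di-tert-butyl (2R,3R)-2,3-bis{(S)-[4-(benzyloxy)-3-methoxyphenyl](hydroxy)methyl}-2,3-dihydroxybutanedioate | COc1cc([C@H](O)[C@](O)(C(=O)OC(C)(C)C)[C@@](O)(C(=O)OC(C)(C)C)[C@@H](O)c2ccc(OCc3ccccc3)c(OC)c2)ccc1OCc1ccccc1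
F4 | step 6 | (1S,2R,3R,4S)-1,4-bis[4-(benzyloxy)-3-methoxyphenyl]-2,3-bis(hydroxymethyl)butane-1,2,3,4-tetrol | COc1cc([C@H](O)[C@](O)(CO)[C@@](O)(CO)[C@@H](O)c2ccc(OCc3ccccc3)c(OC)c2)ccc1OCc1ccccc1
F5 | step 6 | (2R,3R)-2,3-bis{(S)-[4-(benzyloxy)-3-methoxyphenyl](hydroxy)methyl}-2,3-dihydroxybutane-1,4-diyl bis(4-methylbenzenesulfonate) | COc1cc([C@H](O)[C@](O)(COS(=O)(=O)c2ccc(C)cc2)[C@@](O)(COS(=O)(=O)c3ccc(C)cc3)[C@@H](O)c4ccc(OCc5ccccc5)c(OC)c4)ccc1OCc1ccccc1
F6 | step 6 | (2R,2'R)-2,2'-bis{(S)-[4-(benzyloxy)-3-methoxyphenyl](hydroxy)methyl}-2,2'-bioxirane | COc1cc([C@H](O)[C@]2(CO2)[C@@]3(CO3)[C@@H](O)c4ccc(OCc5ccccc5)c(OC)c4)ccc1OCc1ccccc1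
F7 | step 7 | di-tert-butyl (2S,3S)-2,3-dihydroxy-2,3-bis(4-hydroxy-3-methoxybenzoyl)butanedioate | COc1cc(C(=O)[C@](O)(C(=O)OC(C)(C)C)[C@@](O)(C(=O)OC(C)(C)C)C(=O)c2ccc(O)c(OC)c2)ccc1O
F8 | step 7 | (2R,3R)-1,4-bis(4-hydroxy-3-methoxyphenyl)-2,3-bis(hydroxymethyl)butane-1,2,3,4-tetrol (epimers at C1 and C4) | COc1cc(C(O)[C@](O)(CO)[C@@](O)(CO)C(O)c2ccc(O)c(OC)c2)ccc1O
F9 | step 3 | tert-butyl 3-[4-(benzyloxy)-3-methoxyphenyl]-2-bromo-3-oxopropanoate (racemic) | COc1cc(C(=O)C(Br)C(=O)OC(C)(C)C)ccc1OCc1ccccc1
A1 | alternative 1 | cis-1,5-bis[(propan-2-ylideneamino)oxy]-3,7-dioxabicyclo[3.3.0]octane (meso) | C1OC[C@@]2(ON=C(C)C)COC[C@@]12ON=C(C)C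
A2 | alternative 1 | 1-(benzyloxy)-4-iodo-2-methoxybenzene | COc1cc(I)ccc1OCc1ccccc1
A3 | alternative 1 | (1R,2S,5R,6S)-2,6-bis[4-(benzyloxy)-3-methoxyphenyl]-1,5-bis[(propan-2-ylideneamino)oxy]-3,7-dioxabicyclo[3.3.0]octane | COc1cc([C@@H]2OC[C@@]3(ON=C(C)C)[C@H](c4ccc(OCc5ccccc5)c(OC)c4)OC[C@@]23ON=C(C)C)ccc1OCc1ccccc1
A4 | alternative 2 | dimethyl (4R,5R)-2,2-dimethyl-1,3-dioxolane-4,5-dicarboxylate | COC(=O)[C@@H]1OC(C)(C)O[C@H]1C(=O)OC
A5 | alternative 2 | 4-(benzyloxy)-3-methoxybenzaldehyde | COc1cc(C=O)ccc1OCc1ccccc1
A6 | alternative 2 | 1,5-O-isopropylidene-2,6-bis[4-(benzyloxy)-3-methoxyphenyl]-3,7-dioxabicyclo[3.3.0]octane-4,8-dione (propellane bis-lactone) | COc1cc([C@@H]2OC(=O)[C@@]3(OC(C)(C)O4)[C@H](c5ccc(OCc6ccccc6)c(OC)c5)OC(=O)[C@@]234)ccc1OCc1ccccc1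
A7 | alternative 3 | (2S,6S)-2,6-bis[4-(benzyloxy)-3-methoxyphenyl]-1,5-dioxocane-3,7-dione | COc1cc([C@@H]2OCC(=O)[C@H](c3ccc(OCc4ccccc4)c(OC)c3)OCC2=O)ccc1OCc1ccccc1
A8 | alternative 3 | (1R,2S,5R,6S)-2,6-bis[4-(benzyloxy)-3-methoxyphenyl]-3,7-dioxabicyclo[3.3.0]octane-1,5-diol (identical with 13) | COc1cc([C@@H]2OC[C@@]3(O)[C@H](c4ccc(OCc5ccccc5)c(OC)c4)OC[C@@]23O)ccc1OCc1ccccc1
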